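**Retrosynthetic overview**

- Target ⇐ global desilylation ⇐ Weitz–Scheffer epoxidation of the upper enone (C2'=C3') ⇐ ortho-chlorination at C6 ⇐ spiroketal enone, whose 1,3-dioxin ring D (C1'–O–C8–C8a–C1–O) is closed by acid from an epoxy hemiketal.
- Epoxy hemiketal ⇐ key step on an 8'-(3,4-dihydronaphthalen-1-yl)naphthalenone: O2 adds by an ene reaction at C1=C2, is stored as a six-membered 1,2-dioxan-3-ol (C8'–C8a'–C1'–O–O–C1), and this ring contracts to the five-membered ether ring C (C8'–C8a'–C1'–O–C1) while the expelled peroxide oxygen becomes the C2–C3 oxirane; both atoms of O2 end in the target.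
- Enabling feature: the C1' carbonyl of ring B and C1 of ring F sit peri to each other across C8'–C8a', and C1 is flanked in ring F by C2, the C3 methylene and the C4 carbinol stereocentre. A C1 hydroperoxide must therefore close on C1', and its spare oxygen finds an allylic C2=C3 alkene on a face defined by C4.
- Coupled alkene ⇐ Suzuki–Miyaura union (C8'–C1) of an enol triflate made from naphthazarin (C4 set by asymmetric transfer hydrogenation) with an aryl bromide made from naphthalene-1,5-diol (quinone monoketal, then Br, Cl).
- Ring order: rings A/B (upper arene, upper carbocycle) and E/F (lower arene, lower carbocycle) come with the fragments; then 1,2-dioxane (transient) → ring C plus lower oxirane → ring D → upper oxirane.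

Key step: step 10

Remark: locants C1–C8a denote the lower, tetralin-derived unit and C1'–C8a' the upper, naphthalenone-derived unit (C1' is the spiro carbon, C8' carries the bond to C1).
Remark on the chemistry: the hemiketal carbon C1' of the peroxy-hemiketal, of the epoxy hemiketal and of its desilylated form is expected as an equilibrating epimer mixture, so its SMILES carries no descriptor; the tether fixes it at the spiroketal stage.

Step 1
Reactants: 1 naphthazarin (5,8-dihydroxynaphthalene-1,4-dione)
Product: 2 leuconaphthazarin (5,8-dihydroxy-2,3-dihydronaphthalene-1,4-dione)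
Conditions: SnCl2·2H2O, 4 M HCl, 100 °C
Reagents that add atoms: none
Why: SnCl2 reduces the quinone to the tetrahydroxynaphthalene, which should tautomerise to the hydrogen-bonded 2,3-dihydro-1,4-dione (quinone reduction followed by keto–enol tautomerisation); no stereocentre is formed.

Step 2
Reactants: 2 leuconaphthazarin
Product: 3 (R)-4,5,8-trihydroxy-3,4-dihydronaphthalen-1(2H)-one
Conditions: RuCl[(R,R)-TsDPEN](p-cymene) (1 mol %), HCO2H/Et3N (5:2), DMF, 25 °C, argon, stopped after one hydride equivalent
Reagents that add atoms: none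
Why: Noyori asymmetric transfer hydrogenation of an aryl ketone: the two carbonyl groups are homotopic, the (R,R)-ligand should give the (R)-carbinol by analogy with 1-tetralone, and the second carbonyl loses its ortho-acyl activation after the first reduction, so that the reaction can be stopped at the hydroxy ketone.

Step 3
Reactants: 3 (R)-4,5,8-trihydroxy-3,4-dihydronaphthalen-1(2H)-one
Product: 4 (R)-4,5,8-tris(tert-butyldimethylsilyloxy)-3,4-dihydronaphthalen-1(2H)-one
Conditions: TBSCl (4 equiv), imidazole, DMAP (cat.), DMF, 40 °C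
Reagents that add atoms: tert-butyldimethylsilyl chloride, CC(C)(C)[Si](C)(C)Cl
Why: Silyl chloride/imidazole silylation of the secondary alcohol and both phenols (the chelated C8 phenol needs the mild heating), under conditions that should not silylate the ketone enol.

Step 4
Reactants: 4 (R)-4,5,8-tris(tert-butyldimethylsilyloxy)-3,4-dihydronaphthalen-1(2H)-one
Product: 5 (R)-4,5,8-tris(tert-butyldimethylsilyloxy)-3,4-dihydronaphthalen-1-yl trifluoromethanesulfonate
Conditions: PhNTf2, then KN(SiMe3)2 added, THF, −78 → −40 °C
Reagents that add atoms: N-phenylbis(trifluoromethanesulfonimide), O=S(=O)(N(c1ccccc1)S(=O)(=O)C(F)(F)F)C(F)(F)F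
Why: Enol triflate formation: deprotonation at the only α-methylene (C2) and O-triflation of the potassium enolate, with the imide present from the start so that the enolate is trapped before a silyl shift from the peri oxygen can occur.

Step 5
Reactants: 6 naphthalene-1,5-diol
Product: 7 5-hydroxy-4,4-dimethoxynaphthalen-1(4H)-one
Conditions: PhI(OAc)2 (2.1 equiv), MeOH, 0 °C → rt
Reagents that add atoms: methanol, CO
Why: Oxidative dearomatisation of a para-unsubstituted naphthol with PhI(OAc)2 in methanol (two successive two-electron oxidations) should give the p-quinone dimethyl monoketal, with the ketal carbon peri to the remaining phenol and the carbonyl on the far side.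

Step 6
Reactants: 7 5-hydroxy-4,4-dimethoxynaphthalen-1(4H)-one
Product: 8 8-bromo-5-hydroxy-4,4-dimethoxynaphthalen-1(4H)-one
Conditions: NBS (1.0 equiv), MeCN, 0 °C
Reagents that add atoms: N-bromosuccinimide, O=C1CCC(=O)N1Br
Why: Electrophilic aromatic bromination para to the free phenol (NBS in acetonitrile is para-selective), the enone being too electron-poor to react.

Step 7
Reactants: 8 8-bromo-5-hydroxy-4,4-dimethoxynaphthalen-1(4H)-one
Product: 9 8-bromo-6-chloro-5-hydroxy-4,4-dimethoxynaphthalen-1(4H)-one
Conditions: NCS (1.05 equiv), iPr2NH (cat.), CH2Cl2, 0 °C → rt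
Reagents that add atoms: N-chlorosuccinimide, O=C1CCC(=O)N1Cl
Why: Amine-catalysed electrophilic ortho-chlorination of the phenol at C6, the only activated position left on this ring.

Step 8
Reactants: 9 8-bromo-6-chloro-5-hydroxy-4,4-dimethoxynaphthalen-1(4H)-one
Product: 10 8-bromo-6-chloro-4,4-dimethoxy-5-(triisopropylsilyloxy)naphthalen-1(4H)-one
Conditions: NaH, TIPSCl, THF, 0 °C → rt
Reagents that add atoms: triisopropylsilyl chloride, CC(C)[Si](Cl)(C(C)C)C(C)C
Why: O-Silylation of the sodium phenoxide, chosen because the phenol is flanked by chlorine and the peri ketal and because silyl triflates would attack the dimethyl ketal.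

Step 9
Reactants: 5 (R)-4,5,8-tris(tert-butyldimethylsilyloxy)-3,4-dihydronaphthalen-1-yl trifluoromethanesulfonate; 10 8-bromo-6-chloro-4,4-dimethoxy-5-(triisopropylsilyloxy)naphthalen-1(4H)-one
Product: 12 8'-(dihydronaphthalenyl)naphthalenone (C8'–C1 bond; C1=C2 alkene; 4R), via vinyl pinacol boronate 11 (not isolated)
Conditions: B2pin2, Pd(dppf)Cl2 (5 mol %), KOAc, dioxane, 80 °C; then 10, K3PO4, H2O, 70 °C
Reagents that add atoms: none
Why: Miyaura borylation of the enol triflate and Suzuki–Miyaura coupling in one pot; oxidative addition to the C–Br bond next to the carbonyl-bearing carbon should be much faster than to the hindered C–Cl bond, and the C4 stereocentre is not touched.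

Step 10
Reactants: 12 8'-(dihydronaphthalenyl)naphthalenone
Product: 15 epoxy hemiketal (ring C closed; C2–C3 oxirane), via allylic hydroperoxide 13 (not isolated), via 1,2-dioxan-3-ol 14 (not isolated)
Conditions: O2 (1 atm), tetraphenylporphyrin (cat.), white LED, CH2Cl2, −20 °C; then Ti(OiPr)4 (0.2 equiv), 4 Å MS, −20 → 0 °C
Reagents that add atoms: dioxygen, O=O
Why: Proposed new method: singlet oxygen should undergo a Schenck ene reaction at the C1=C2 alkene (only C3 carries allylic hydrogens), the hydroperoxide 13 then adds to the peri C1' ketone to close the strain-free six-membered 1,2-dioxan-3-ol 14 (6-exo-trig hemiketalisation, ring C8'–C8a'–C1'–O–O–C1), and Ti(OiPr)4 is expected to draw the hydroperoxide out of this ring–chain equilibrium as a titanium alkylperoxide, pass the ketal-side peroxide oxygen to the C2=C3 alkene of a titanium-bound allylic alkoxide and let the remaining C1 alkoxide re-close on C1' (5-exo-trig), so that the dioxane contracts to ring C by extrusion of one oxygen, which ends as the oxirane. The closest known reaction type is the Ti(OiPr)4- or VO(acac)2-catalysed oxygen transfer of singlet-oxygen-derived allylic hydroperoxides to 2,3-epoxy alcohols (one-pot photooxygenation/epoxidation of alkenes); new here is that the hydroperoxide is stored as a cyclic peroxy-hemiketal and that the liberated alcohol is caught by the same ketone. C1 is controlled by C4: peri strain with the C5 silyl ether holds the C4 OTBS group pseudo-axial, the only C3–H aligned with the alkene π system is the pseudo-axial one on the opposite face, and suprafacial ene attack there puts the C1–O bond trans to the C4–O bond. C2 and C3 are controlled by oxygen delivery from titanium bound to the C1 oxygen, that is syn to this oxygen, which is also the face left open by the upper aryl group on C1 and by the C4 OTBS group. The step needs chemoselectivity for the trisubstituted styrenyl alkene over the enone (electron-poor, inert to singlet oxygen and to the electrophilic titanium peroxide) and over the arenes (all phenols silylated), and ene reaction over (4+2) addition, which the fixed, well-aligned allylic C–H of the dihydronaphthalene should secure. C1' is formed as a hemiketal epimer mixture, which is of no consequence.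

Step 11
Reactants: 15 epoxy hemiketal
Product: 17 spiroketal enone (rings C and D closed at C1'; C4' ketone), via hydroquinone hemiketal 16 (not isolated)
Conditions: TBAF (2.2 equiv), AcOH, THF, 0 °C, argon; then CSA (excess over acetate), H2O, rt
Reagents that add atoms: water, O
Why: Fluoride should cleave the two phenolic TBS ethers far faster than the hindered phenolic TIPS ether and the secondary alkyl TBS ether, and acid then ionises the hemiketal to a benzylic, allylic oxocarbenium ion that the C8 phenol captures (6-endo spiroketalisation, the tether allowing only one configuration at C1') while the dimethyl ketal is hydrolysed to the C4' ketone (acetal exchange and hydrolysis).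

Step 12
Reactants: 17 spiroketal enone
Product: 18 6-chloro spiroketal enone
Conditions: NCS (1.05 equiv), iPr2NH (cat.), CH2Cl2, 0 °C
Reagents that add atoms: N-chlorosuccinimide, O=C1CCC(=O)N1Cl
Why: Electrophilic ortho-chlorination of the only free phenol: C6 is ortho to the hydroxyl, the para position carries the ketal oxygen, and the silylated upper arene and the enone are not nucleophilic enough to compete.

Step 13
Reactants: 18 6-chloro spiroketal enone
Product: 19 bis-epoxide (C2'–C3' oxirane anti to the aryloxy oxygen on C1')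
Conditions: t-BuOOH (in decane), DBU, CH2Cl2, 0 °C
Reagents that add atoms: tert-butyl hydroperoxide, CC(C)(C)OO
Why: Weitz–Scheffer nucleophilic epoxidation of the enone: the tert-butyl peroxide anion should add to C2' anti to the pseudo-axial aryloxy oxygen on C1', which holds the lower arene over that face, so that the oxirane forms on the side of the ring C oxygen, and the C4 silyl ether prevents a Payne rearrangement of the lower oxirane under base.

Step 14
Reactants: 19 bis-epoxide
Product: 20 target
Conditions: Et3N·3HF, MeCN, rt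
Reagents that add atoms: none
Why: Fluoride-mediated desilylation of the alkyl TBS and aryl TIPS ethers under nearly neutral conditions, which should leave both oxiranes, the ketone and the spiroketal untouched; no stereocentre is affected.

**Compound list**

1 | naphthazarin (5,8-dihydroxynaphthalene-1,4-dione) | O=C1C=CC(=O)c2c(O)ccc(O)c12 | starting material
2 | leuconaphthazarin (5,8-dihydroxy-2,3-dihydronaphthalene-1,4-dione) | O=C1CCC(=O)c2c(O)ccc(O)c12 | intermediate
3 | (R)-4,5,8-trihydroxy-3,4-dihydronaphthalen-1(2H)-one | O=C1CC[C@@H](O)c2c(O)ccc(O)c12 | intermediate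
4 | (R)-4,5,8-tris(tert-butyldimethylsilyloxy)-3,4-dihydronaphthalen-1(2H)-one | O=C1CC[C@@H](O[Si](C)(C)C(C)(C)C)c2c(O[Si](C)(C)C(C)(C)C)ccc(O[Si](C)(C)C(C)(C)C)c12 | intermediate
5 | (R)-4,5,8-tris(tert-butyldimethylsilyloxy)-3,4-dihydronaphthalen-1-yl trifluoromethanesulfonate | O=S(=O)(OC1=CC[C@@H](O[Si](C)(C)C(C)(C)C)c2c(O[Si](C)(C)C(C)(C)C)ccc(O[Si](C)(C)C(C)(C)C)c12)C(F)(F)F | intermediate
6 | naphthalene-1,5-diol | Oc1cccc2c(O)cccc12 | starting material
7 | 5-hydroxy-4,4-dimethoxynaphthalen-1(4H)-one | COC1(OC)C=CC(=O)c2cccc(O)c12 | intermediate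
8 | 8-bromo-5-hydroxy-4,4-dimethoxynaphthalen-1(4H)-one | COC1(OC)C=CC(=O)c2c(Br)ccc(O)c12 | intermediate
9 | 8-bromo-6-chloro-5-hydroxy-4,4-dimethoxynaphthalen-1(4H)-one | COC1(OC)C=CC(=O)c2c(Br)cc(Cl)c(O)c12 | intermediate
10 | 8-bromo-6-chloro-4,4-dimethoxy-5-(triisopropylsilyloxy)naphthalen-1(4H)-one | COC1(OC)C=CC(=O)c2c(Br)cc(Cl)c(O[Si](C(C)C)(C(C)C)C(C)C)c12 | intermediate
11 | 2-[(R)-4,5,8-tris(tert-butyldimethylsilyloxy)-3,4-dihydronaphthalen-1-yl]-4,4,5,5-tetramethyl-1,3,2-dioxaborolane | CC1(C)OB(OC1(C)C)C1=CC[C@@H](O[Si](C)(C)C(C)(C)C)c2c(O[Si](C)(C)C(C)(C)C)ccc(O[Si](C)(C)C(C)(C)C)c12 | intermediate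
12 | 6-chloro-4,4-dimethoxy-5-(triisopropylsilyloxy)-8-[(4R)-4,5,8-tris(tert-butyldimethylsilyloxy)-3,4-dihydronaphthalen-1-yl]naphthalen-1(4H)-one | COC1(OC)C=CC(=O)c2c(C3=CC[C@@H](O[Si](C)(C)C(C)(C)C)c4c(O[Si](C)(C)C(C)(C)C)ccc(O[Si](C)(C)C(C)(C)C)c34)cc(Cl)c(O[Si](C(C)C)(C(C)C)C(C)C)c12 | intermediate
13 | open hydroperoxy ketone: 8-[(4R)-1-hydroperoxy-4,5,8-tris(tert-butyldimethylsilyloxy)-1,4-dihydronaphthalen-1-yl] analogue of 12, C1 hydroperoxide trans to the C4 silyloxy group, alkene at C2=C3 | COC1(OC)C=CC(=O)c2c([C@@]3(OO)C=C[C@@H](O[Si](C)(C)C(C)(C)C)c4c(O[Si](C)(C)C(C)(C)C)ccc(O[Si](C)(C)C(C)(C)C)c34)cc(Cl)c(O[Si](C(C)C)(C(C)C)C(C)C)c12 | intermediate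
14 | peri-fused 1,2-dioxan-3-ol (cyclic peroxy-hemiketal of 13; ring C8'–C8a'–C1'(OH)–O–O–C1; C1' epimers) | COC1(OC)C=CC2(O)OO[C@@]3(C=C[C@@H](O[Si](C)(C)C(C)(C)C)c4c(O[Si](C)(C)C(C)(C)C)ccc(O[Si](C)(C)C(C)(C)C)c34)c3cc(Cl)c(O[Si](C(C)C)(C(C)C)C(C)C)c1c32 | intermediate
15 | epoxy hemiketal: five-membered ring C (C8'–C8a'–C1'(OH)–O–C1), C2–C3 oxirane syn to the ring oxygen on C1 and anti to the C4 silyloxy group; C1' epimers | COC1(OC)C=CC2(O)O[C@@]3([C@@H]4O[C@@H]4[C@@H](O[Si](C)(C)C(C)(C)C)c4c(O[Si](C)(C)C(C)(C)C)ccc(O[Si](C)(C)C(C)(C)C)c34)c3cc(Cl)c(O[Si](C(C)C)(C(C)C)C(C)C)c1c32 | intermediate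
16 | hydroquinone hemiketal: 15 with free C5 and C8 phenols | COC1(OC)C=CC2(O)O[C@@]3([C@@H]4O[C@@H]4[C@@H](O[Si](C)(C)C(C)(C)C)c4c(O)ccc(O)c34)c3cc(Cl)c(O[Si](C(C)C)(C(C)C)C(C)C)c1c32 | intermediate
17 | spiroketal enone: rings C and D closed at spiro C1', C2'=C3'–C4'=O enone, lower C2–C3 oxirane, C4 OTBS, C5 OH, C5' OTIPS, C6' Cl | O=C1c2c(O[Si](C(C)C)(C(C)C)C(C)C)c(Cl)cc3c2[C@@]2(Oc4ccc(O)c5c4[C@]3(O2)[C@@H]2O[C@@H]2[C@H]5O[Si](C)(C)C(C)(C)C)C=C1 | intermediate
18 | 6-chloro spiroketal enone (17 chlorinated ortho to the C5 hydroxyl) | O=C1c2c(O[Si](C(C)C)(C(C)C)C(C)C)c(Cl)cc3c2[C@@]2(Oc4cc(Cl)c(O)c5c4[C@]3(O2)[C@@H]2O[C@@H]2[C@H]5O[Si](C)(C)C(C)(C)C)C=C1 | intermediate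
19 | bis-epoxide: 18 with C2'–C3' oxirane anti to the aryloxy oxygen on C1' | O=C1c2c(O[Si](C(C)C)(C(C)C)C(C)C)c(Cl)cc3c2[C@@]2(Oc4cc(Cl)c(O)c5c4[C@]3(O2)[C@@H]2O[C@@H]2[C@H]5O[Si](C)(C)C(C)(C)C)[C@@H]2O[C@H]12 | intermediate
20 | target CNP0289684.3 (lower oxirane syn to the ring C oxygen and anti to the C4 hydroxyl; upper oxirane anti to the aryloxy oxygen) | O=C1c2c(O)c(Cl)cc3c2[C@@]2(Oc4cc(Cl)c(O)c5c4[C@]3(O2)[C@@H]2O[C@@H]2[C@H]5O)[C@@H]2O[C@H]12 | target

**Totals and risks**

Total steps: 14. Longest linear sequence: 10 steps (steps 1–4 then 9–14; the branch 5–8 then 9–14 is equally long).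

Steps most likely to fail:

Step 10 (proposed new method). The oxygen transfer from the masked hydroperoxide may be outrun by Hock-type fragmentation or by loss of hydrogen peroxide or silanol with aromatisation of ring F. The titanium alkylperoxide may also fail to enter the bimolecular oxygen-transfer manifold because the hydroperoxide rests in the cyclic form. A further danger is (4+2) addition of singlet oxygen across C2=C1–C8a=C8 in place of the ene reaction. Fallback with known chemistry, setting out from 12: the photooxygenation is run as before and the cold solution of 13 and 14 is treated with PPh3, which reduces the hydroperoxide to the tertiary allylic alcohol. This alcohol should close directly on the peri ketone to the five-membered allylic hemiketal F1. Hydroxyl-directed epoxidation of F1 with VO(acac)2 and t-BuOOH in CH2Cl2, syn to the C1 oxygen, then gives 15, where the fallback comes back to the route. Ring C is then closed directly and the second oxygen comes from the external peroxide.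

Step 2. Over-reduction to the diol, slow or poorly selective hydride transfer to the chelated ortho-hydroxyaryl ketone, and air oxidation of the hydroquinone may erode yield and enantiopurity. Fallback, setting out from 2: both phenols are silylated first (TBSCl, imidazole, DMF) to the bis-silyl dione F2. Corey–Bakshi–Shibata reduction with (S)-Me-CBS oxazaborolidine and BH3·SMe2 (one hydride equivalent, THF, −20 °C) then gives the (R)-hydroxy ketone F3. Silylation of the remaining alcohol (TBSCl, imidazole) returns to the route at 4.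

Step 9. Transmetalation and reductive elimination between two peri-hindered partners may be slow, so that protodeboronation of 11 or competing reaction at the C–Cl bond takes over. Fallback, setting out from 4 and 10: Barluenga coupling. Ketone 4 is condensed with TsNHNH2 (MeOH, 60 °C) to the N-tosylhydrazone F4. F4 is then coupled with 10 using Pd2(dba)3, XPhos and LiOtBu in dioxane at 90 °C. Palladium carbene formation, aryl migration and β-hydride elimination towards C2 should give 12 directly, where the fallback comes back to the route without enol triflate or boronate.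

Further compounds
F1 | step 10 | five-membered allylic hemiketal (ring C closed, C2=C3 alkene, C1' epimers) | COC1(OC)C=CC2(O)O[C@@]3(C=C[C@@H](O[Si](C)(C)C(C)(C)C)c4c(O[Si](C)(C)C(C)(C)C)ccc(O[Si](C)(C)C(C)(C)C)c34)c3cc(Cl)c(O[Si](C(C)C)(C(C)C)C(C)C)c1c32
F2 | step 2 | 5,8-bis(tert-butyldimethylsilyloxy)-2,3-dihydronaphthalene-1,4-dione | O=C1CCC(=O)c2c(O[Si](C)(C)C(C)(C)C)ccc(O[Si](C)(C)C(C)(C)C)c12
F3 | step 2 | (R)-4-hydroxy-5,8-bis(tert-butyldimethylsilyloxy)-3,4-dihydronaphthalen-1(2H)-one | O=C1CC[C@@H](O)c2c(O[Si](C)(C)C(C)(C)C)ccc(O[Si](C)(C)C(C)(C)C)c12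
F4 | step 9 | N-tosylhydrazone of ketone 4 | Cc1ccc(cc1)S(=O)(=O)NN=C1CC[C@@H](O[Si](C)(C)C(C)(C)C)c2c(O[Si](C)(C)C(C)(C)C)ccc(O[Si](C)(C)C(C)(C)C)c12
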